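The plan reads the N1(CH3)–C5(CH2Ar) edge of the imidazole ring as the N–Cα unit and side chain of N-methyl-O-methyltyrosine, C2 as a formyl carbon, and C4/N3 as the C=N of an N-sulfonyl imine of 4-methoxyphenylglyoxal. The ring is therefore cut at C4–C5 and C2–N3. One decarboxylative (3+2) cycloaddition of the derived münchnone should assemble the fully substituted 4-aroylimidazole, with the amino acid carboxyl leaving as carbon dioxide and the sulfonyl group as sulfinate. The precursor is the N-formyl-N-methyl amino acid, of either configuration. The ketone is then reduced enantioselectively to the (R)-carbinol, and C2 is aminated and condensed with 1-methylparabanic acid.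

Key step: step 4

Remark: 4 is supplied as its monohydrate and is dried azeotropically at the start of step 3; the configuration at C-α of 2 and 3 is of no consequence, because that carbon becomes sp2 (C5 of the imidazole) in step 4.

Step 1
Reactants: 1 O-methyl-L-tyrosine
Product: 2 N-formyl-O-methyl-L-tyrosine
Conditions: HCO2H, Ac2O, 0 °C → rt
Reagents that add atoms: formic acid, O=CO (delivered as acetic formic anhydride)
Why: Acetic formic anhydride, generated in the flask, transfers its more electrophilic formyl group to the amino nitrogen (N-formylation of an α-amino acid by a mixed anhydride), and the aryl methyl ether and the carboxyl group are not touched.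

Step 2
Reactants: 2 N-formyl-O-methyl-L-tyrosine
Product: 3 N-formyl-N-methyl-O-methyltyrosine
Conditions: NaH (3 equiv), MeI (8 equiv), THF, 0 °C → rt; then H2O, aq. HCl to pH 2
Reagents that add atoms: iodomethane, CI
Why: Sodium hydride forms the carboxylate/formamide dianion, whose nitrogen is methylated by iodomethane while the sodium carboxylate stays unreactive in THF (N-alkylation of a secondary amide anion), and any loss of configuration at C-α is immaterial for step 4.

Step 3
Reactants: 4 4-methoxyphenylglyoxal, 5 p-toluenesulfonyl isocyanate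
Product: 6 N-[2-(4-methoxyphenyl)-2-oxoethylidene]-4-methylbenzenesulfonamide
Conditions: PhMe, reflux, azeotropic removal of water; then 5 (1.0 equiv), AlCl3 (2 mol %), reflux; evaporate, use crude
Reagents that add atoms: none
Why: The sulfonyl isocyanate adds across the electron-poor aldehyde carbonyl and the four-membered adduct expels carbon dioxide (isocyanate–carbonyl metathesis, the usual entry to N-sulfonyl imines of glyoxylic aldehydes), the conjugated aryl ketone being too unreactive to compete, and the water-free procedure suits a moisture-sensitive imine.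

Step 4
Reactants: 3 N-formyl-N-methyl-O-methyltyrosine, 6 N-[2-(4-methoxyphenyl)-2-oxoethylidene]-4-methylbenzenesulfonamide
Product: 9 (4-methoxyphenyl)[5-(4-methoxybenzyl)-1-methyl-1H-imidazol-4-yl]methanone, via münchnone 7 (not isolated), via bicyclic cycloadduct 8 (not isolated)
Conditions: DIC (1.2 equiv), 6 (1.5 equiv), CH2Cl2, 0 °C → rt, slow addition of 3; then aq. NaHCO3
Reagents that add atoms: none
Why: DIC dehydrates 3 to the mesoionic oxazolium olate 7, a cyclic azomethine ylide, and is preferred to an acid anhydride because it offers no acyl group that could intercept C4 of 7 in a Dakin–West pathway. The enolate-like C4 of 7 (the former α-carbon) attacks the imine carbon of 6 and the sulfonamide nitrogen closes onto C2 of 7 (the former formyl carbon), a concerted but asynchronous (3+2) cycloaddition that gives 8. Adduct 8 should lose carbon dioxide by cycloreversion and then p-toluenesulfinic acid by elimination, which aromatises the ring; the closest known reaction type is the (3+2) cycloaddition of münchnones with N-sulfonyl aldimines to give imidazoles. The imidazole ring is thus closed intermolecularly, both of its new bonds (C4–C5 and C2–N3, imidazole numbering) being made in the cycloaddition and none in a separate cyclisation. No stereocentre is created, since the sp3 centres of 8 are erased on aromatisation. The step needs regiocontrol, which rests on the polarity match between the nucleophilic C4 of 7 and an imine carbon activated by both the sulfonyl and the aroyl group, and chemoselectivity over self-condensation of the 2-unsubstituted münchnone, which rests on adding 3 slowly to DIC and an excess of 6 so that the dipole is trapped as it forms.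

Step 5
Reactants: 9 (4-methoxyphenyl)[5-(4-methoxybenzyl)-1-methyl-1H-imidazol-4-yl]methanone
Product: 10 (R)-[5-(4-methoxybenzyl)-1-methyl-1H-imidazol-4-yl](4-methoxyphenyl)methanol
Conditions: RuCl(p-cymene)(TsDPEN) (2 mol %, the enantiomer that gives the (R)-carbinol), HCO2H/Et3N (5:2), CH2Cl2, 30 °C; then aq. NaHCO3
Reagents that add atoms: none
Why: In this Noyori–Ikariya asymmetric transfer hydrogenation the Ru–H/N–H pair delivers hydride and proton through a six-membered transition state in which the unhindered 4-methoxyphenyl ring is expected to sit next to the p-cymene ligand (C–H/π contact) and the ortho-substituted imidazolyl ring in the distal site, so that the catalyst of the required handedness should add hydride to the Si face and set the (R)-carbinol, while the formic acid medium protonates N3, which activates the ketone and keeps the heterocycle off the metal.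

Step 6
Reactants: 10 (R)-[5-(4-methoxybenzyl)-1-methyl-1H-imidazol-4-yl](4-methoxyphenyl)methanol
Product: 12 (R)-[2-azido-5-(4-methoxybenzyl)-1-methyl-1H-imidazol-4-yl](4-methoxyphenyl)methanol, via C2-lithio lithium alkoxide 11 (not isolated)
Conditions: n-BuLi (2.2 equiv), THF, −78 °C; then 2,4,6-triisopropylbenzenesulfonyl azide (1.3 equiv), −78 °C → rt; then H2O
Reagents that add atoms: 2,4,6-triisopropylbenzenesulfonyl azide, CC(C)c1cc(C(C)C)c(S(=O)(=O)N=[N+]=[N-])c(C(C)C)c1
Why: This is C2 lithiation of a 1-methylimidazole followed by electrophilic azide transfer from a sulfonyl azide, in which the first equivalent of base turns the hydroxyl group into a lithium alkoxide that protects it and shuts down deprotonation at the carbinol carbon, the second removes the most acidic ring proton at C2, and the hindered sulfonyl azide hands its azido group to carbon with loss of sulfinate while its shielded sulfur resists the alkoxide.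

Step 7
Reactants: 12 (R)-[2-azido-5-(4-methoxybenzyl)-1-methyl-1H-imidazol-4-yl](4-methoxyphenyl)methanol
Product: 14 (R)-[2-amino-5-(4-methoxybenzyl)-1-methyl-1H-imidazol-4-yl](4-methoxyphenyl)methanol, via iminophosphorane 13 (not isolated)
Conditions: PMe3 (1 M in THF, 1.5 equiv), THF, 0 °C → rt; then H2O, 50 °C
Reagents that add atoms: none
Why: In this Staudinger reduction the phosphine adds to the terminal azide nitrogen, dinitrogen is lost and the iminophosphorane is hydrolysed to the 2-aminoimidazole under neutral to basic, hydrogen-free conditions, so the acid- and hydrogenolysis-prone diaryl carbinol should keep its configuration and the water-soluble phosphine oxide is easily removed.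

Step 8
Reactants: 14 (R)-[2-amino-5-(4-methoxybenzyl)-1-methyl-1H-imidazol-4-yl](4-methoxyphenyl)methanol, 15 1-methylparabanic acid
Product: 19 (R)-4-({4-[hydroxy(4-methoxyphenyl)methyl]-5-(4-methoxybenzyl)-1-methyl-1H-imidazol-2-yl}amino)-1-methyl-1H-imidazole-2,5-dione, via silylated methylparabanic acid 16 (not isolated), via O-trimethylsilyl ether of the amine 17 (not isolated), via O-trimethylsilyl ether of the target 18 (not isolated)
Conditions: 15 (1.5 equiv), BSA (3.5 equiv), MeCN, 80 °C; then 14, PhMe, 110 °C; then MeOH, KF (cat.), rt
Reagents that add atoms: none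
Why: In this condensation of a 2-aminoimidazole with silyl-activated 1-methylparabanic acid, BSA converts the N3–H/C4=O unit of 15 into an O-silyl imidate and caps the carbinol as its trimethylsilyl ether, the exocyclic amine adds to C4 of 16 (the only carbonyl activated as an imidate) with loss of trimethylsilanol to give the amidine tautomer of the target, and fluoride-catalysed methanolysis then frees the hydroxyl group without acid, leaving the (R)-centre untouched.

Compound list
1 | O-methyl-L-tyrosine | COc1ccc(C[C@H](N)C(=O)O)cc1 | starting material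
2 | N-formyl-O-methyl-L-tyrosine | COc1ccc(C[C@H](NC=O)C(=O)O)cc1 | intermediate
3 | N-formyl-N-methyl-O-methyltyrosine (drawn as the (S)-form; the configuration is not needed) | COc1ccc(C[C@H](N(C)C=O)C(=O)O)cc1 | intermediate
4 | 4-methoxyphenylglyoxal (supplied as the monohydrate) | COc1ccc(C(=O)C=O)cc1 | starting material
5 | p-toluenesulfonyl isocyanate | Cc1ccc(S(=O)(=O)N=C=O)cc1 | starting material
6 | (E)-N-[2-(4-methoxyphenyl)-2-oxoethylidene]-4-methylbenzenesulfonamide | COc1ccc(C(=O)/C=N/S(=O)(=O)c2ccc(C)cc2)cc1 | intermediate
7 | 4-(4-methoxybenzyl)-3-methyl-1,3-oxazol-3-ium-5-olate (münchnone) | COc1ccc(Cc2c([O-])oc[n+]2C)cc1 | intermediate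
8 | 6-(4-methoxybenzoyl)-4-(4-methoxybenzyl)-7-methyl-5-tosyl-2-oxa-5,7-diazabicyclo[2.2.1]heptan-3-one (configuration immaterial) | CN1C2OC(=O)C1(Cc1ccc(OC)cc1)C(C(=O)c1ccc(OC)cc1)N2S(=O)(=O)c1ccc(C)cc1 | intermediate
9 | (4-methoxyphenyl)[5-(4-methoxybenzyl)-1-methyl-1H-imidazol-4-yl]methanone | COc1ccc(Cc2c(C(=O)c3ccc(OC)cc3)ncn2C)cc1 | intermediate
10 | (R)-[5-(4-methoxybenzyl)-1-methyl-1H-imidazol-4-yl](4-methoxyphenyl)methanol | COc1ccc(Cc2c([C@H](O)c3ccc(OC)cc3)ncn2C)cc1 | intermediate
11 | C2-lithio lithium alkoxide of 10, (R) | COc1ccc(Cc2c([C@H](O[Li])c3ccc(OC)cc3)nc([Li])n2C)cc1 | intermediate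
12 | (R)-[2-azido-5-(4-methoxybenzyl)-1-methyl-1H-imidazol-4-yl](4-methoxyphenyl)methanol | COc1ccc(Cc2c([C@H](O)c3ccc(OC)cc3)nc(N=[N+]=[N-])n2C)cc1 | intermediate
13 | (R)-(4-methoxyphenyl){5-(4-methoxybenzyl)-1-methyl-2-[(trimethylphosphoranylidene)amino]-1H-imidazol-4-yl}methanol | COc1ccc(Cc2c([C@H](O)c3ccc(OC)cc3)nc(N=P(C)(C)C)n2C)cc1 | intermediate
14 | (R)-[2-amino-5-(4-methoxybenzyl)-1-methyl-1H-imidazol-4-yl](4-methoxyphenyl)methanol | COc1ccc(Cc2c([C@H](O)c3ccc(OC)cc3)nc(N)n2C)cc1 | intermediate
15 | 1-methylimidazolidine-2,4,5-trione (1-methylparabanic acid) | CN1C(=O)NC(=O)C1=O | starting material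
16 | 1-methyl-4-(trimethylsilyloxy)-1H-imidazole-2,5-dione | CN1C(=O)N=C(O[Si](C)(C)C)C1=O | intermediate
17 | O-trimethylsilyl ether of 14, (R) | COc1ccc(Cc2c([C@H](O[Si](C)(C)C)c3ccc(OC)cc3)nc(N)n2C)cc1 | intermediate
18 | O-trimethylsilyl ether of 19, (R) | COc1ccc(Cc2c([C@H](O[Si](C)(C)C)c3ccc(OC)cc3)nc(NC3=NC(=O)N(C)C3=O)n2C)cc1 | intermediate
19 | (R)-4-({4-[hydroxy(4-methoxyphenyl)methyl]-5-(4-methoxybenzyl)-1-methyl-1H-imidazol-2-yl}amino)-1-methyl-1H-imidazole-2,5-dione (CNP0288484.1) | COc1ccc(Cc2c([C@H](O)c3ccc(OC)cc3)nc(NC3=NC(=O)N(C)C3=O)n2C)cc1 | target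

Total step count: 8. Longest linear sequence: 7 (steps 1, 2, 4, 5, 6, 7, 8); step 3 is the one-step side branch.

Steps most likely to fail

Step 4. The transient C2-unsubstituted münchnone may condense with itself, or the acyl imine may hydrolyse or oligomerise, faster than the two partners meet, and regiocontrol may erode with so small a C2 substituent. In the fallback the aroyl group is no longer carried through the cycloaddition but attached afterwards. It sets out from 3 and 5. Ethyl glyoxylate and 5 give ethyl 2-(tosylimino)acetate F1, an isolable and well-behaved electrophilic imine. F1 is combined with 3 and DIC as in step 4 to give ethyl 5-(4-methoxybenzyl)-1-methyl-1H-imidazole-4-carboxylate F2. F2 is converted with N,O-dimethylhydroxylamine hydrochloride and iPrMgCl into N-methoxy-5-(4-methoxybenzyl)-N,1-dimethyl-1H-imidazole-4-carboxamide F3. Addition of 4-methoxyphenylmagnesium bromide to F3 then gives ketone 9, where the route is rejoined.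

Step 5. Facial discrimination between two aryl-type substituents may be poor, and turnover may stall if the imidazole binds ruthenium. The configuration of 10 is to be confirmed before material is carried on. The fallback replaces asymmetric catalysis by resolution. It sets out from 9, which NaBH4 in MeOH reduces to the racemic carbinol F4. Preparative chromatography on a polysaccharide carbamate chiral stationary phase separates F4 into 10 and its (S)-enantiomer F5. F5 is oxidised back to 9 with MnO2 and recycled. The route is rejoined at 10.

Step 6. C2 metalation of a poorly soluble dilithio species may be incomplete, or the sulfonyl group may be transferred to the alkoxide in place of the azido group to carbon. The fallback masks the hydroxyl group. It sets out from 10, which TBSCl and imidazole in DMF convert into (R)-4-[(tert-butyldimethylsilyloxy)(4-methoxyphenyl)methyl]-5-(4-methoxybenzyl)-1-methyl-1H-imidazole F6. One equivalent of n-BuLi at −78 °C and the same sulfonyl azide give the 2-azido silyl ether F7. Bu4NF buffered with AcOH in THF at 0 °C then releases 12, where the route is rejoined.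

Further compounds
F1 | step 4 | ethyl (E)-2-(tosylimino)acetate | CCOC(=O)/C=N/S(=O)(=O)c1ccc(C)cc1
F2 | step 4 | ethyl 5-(4-methoxybenzyl)-1-methyl-1H-imidazole-4-carboxylate | CCOC(=O)c1ncn(C)c1Cc1ccc(OC)cc1
F3 | step 4 | N-methoxy-5-(4-methoxybenzyl)-N,1-dimethyl-1H-imidazole-4-carboxamide | CON(C)C(=O)c1ncn(C)c1Cc1ccc(OC)cc1
F4 | step 5 | racemic [5-(4-methoxybenzyl)-1-methyl-1H-imidazol-4-yl](4-methoxyphenyl)methanol | COc1ccc(Cc2c(C(O)c3ccc(OC)cc3)ncn2C)cc1
F5 | step 5 | (S)-[5-(4-methoxybenzyl)-1-methyl-1H-imidazol-4-yl](4-methoxyphenyl)methanol | COc1ccc(Cc2c([C@@H](O)c3ccc(OC)cc3)ncn2C)cc1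
F6 | step 6 | (R)-4-[(tert-butyldimethylsilyloxy)(4-methoxyphenyl)methyl]-5-(4-methoxybenzyl)-1-methyl-1H-imidazole | COc1ccc(Cc2c([C@H](O[Si](C)(C)C(C)(C)C)c3ccc(OC)cc3)ncn2C)cc1
F7 | step 6 | (R)-2-azido-4-[(tert-butyldimethylsilyloxy)(4-methoxyphenyl)methyl]-5-(4-methoxybenzyl)-1-methyl-1H-imidazole | COc1ccc(Cc2c([C@H](O[Si](C)(C)C(C)(C)C)c3ccc(OC)cc3)nc(N=[N+]=[N-])n2C)cc1
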